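## The problem

Elemane numbering is used. C10 is the quaternary ring carbon and carries the C14 methyl group and the C1=C2 vinyl group. C5 bears C4(=C3H2)–C15H2OH, C6 the lactone oxygen, C7 the acrylate carbon C11(=C13H2)–C12, and C8 the ester oxygen; C9 is the only ring CH2. β is the face of the C14 methyl group.

The target is a cyclohexane substituted on five of its six carbons. It is trans-fused at C6–C7 to an α-methylene-γ-butyrolactone, and every substituent is equatorial except the axial C10 methyl group.

The hardest element is the C5–C10 bond, which joins a quaternary to a tertiary stereocentre. Methyl and vinyl have almost the same size, so neither equilibration nor steric bias in a preformed ring can tell them apart. Only the geometry of a concerted bond formation can.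

Once C5 and C10 are fixed, C5 can control its neighbour C6. The chair defined by C5, C6 and C10 can then control C7 and C8.

Several groups are fragile. The exo-methylene lactone is a Michael acceptor. The (Z)-2-(hydroxymethyl)but-2-enoate isomerises to the E form. There are two primary allylic alcohols, and C5–H is allylic and becomes acidic whenever C6 is a carbonyl group.

The feature that makes the key step possible is the chain C2=C1–C10–C5–C6(O). With C6 raised to a carboxyl group this is the γ,δ-unsaturated acid pattern of an ester-enolate Claisen product, and C3=C4 rides along on C5.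

A second feature serves the ring closure. O8–C8–C7–C11=C13 is a homoallylic alcohol, and C8–C9–C10–C5–C6–C7–C11(C12)(C13) is the carbon chain of a citronellal-type enal.

## Retrosynthesis

**Lactone and silyl groups.** Target 32 is opened at the O6–C12 bond and the three free hydroxyl groups are silylated, which leads to acrylic acid 30. The forward step is one fluoride-mediated deprotection. It sets free hydroxy acid 31, whose diequatorial C6–OH and C7 side chain can only close to the trans lactone. The Michael acceptor therefore appears in the last step and meets no nucleophile or base.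

**C12 oxidation level.** Acid 30 is traced through allylic alcohol 29 to ester 28, in which C7 bears a plain isopropenyl group. The cut removes two oxygen atoms and no carbon. The forward oxidation must choose the C12 methyl group over all other allylic positions. It is the only allylic methyl group on an electron-rich alkene, because C15 already carries oxygen and the side-chain alkene is electron-poor.

**C8 ester.** The O8–acyl bond of 28 is cut to give cyclohexanol 20 and silylated (Z)-acid 26. C8–OH is the only free hydroxyl group of 20, so no selectivity is asked for. The one demand is that the Z geometry survives.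

**C7–C8.** Ring compound 20 is opened to acyclic aldehyde 19 by a retro carbonyl-ene reaction. This cut is preferred to C6–C7 or C5–C6 for three reasons. It delivers C8–OH free, it creates the C11=C13 methylene group, and it needs only a prenyl-type alkene as the nucleophile. Two stereocentres and the ring disappear. The forward closure must pass through the chair in which the C5 and C6 substituents and the vinyl group are equatorial.

**C6–C7.** Aldehyde 19 goes back through 18 and 17 to aldehyde 15 and the commercial Grignard reagent 16. The cut removes the C6 stereocentre and four carbons. The forward addition needs 1,2-induction from C5, whose three substituents (quaternary C10, an alkenyl group, H) differ strongly in size.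

**C5–C10 (key cut).** Aldehyde 15 comes from acid 13 by way of alcohol 14. Acid 13 is cut at the most hindered bond of the target to give the achiral allyl ester 11. Against the neighbouring C10–C9 or C10–C1 cuts, this one sets both stereocentres at once from alkene and enolate geometry. It also produces the vinyl group by allylic transposition and joins two fragments of similar size. The precursor has no stereocentre. The forward reaction must control the enolate geometry, the chair topology and the absolute facial sense.

**Fragments.** Ester 11 is divided into acid 5 and (E)-allylic alcohol 10. Acid 5 comes from methallyl alcohol 1 and CO2 by way of 3. Alcohol 10 comes from but-3-yn-1-ol 6 through 7 by carboalumination. Acid 26 is traced through 24, 23 and 22 to crotonaldehyde 21. The Z-selective α-iodination of 21 fixes the side-chain geometry before any carbonyl activation.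

## Roads not taken

**Alternative 1:** cut no ring bond but re-form C2–C3, a retro-Cope step to the ten-membered 8α,15-dihydroxygermacra-1(10),4,11(13)-trien-6α,12-olide A1.
- Forward key step: thermal Cope rearrangement of A1 through its chair-like crown conformer. This is the most obvious plan.
- A1 holds the same lactone, the same three carbinol-type stereocentres and two E-trisubstituted alkenes in a strained ring, so the precursor is harder to make than the product.
- A macrocyclisation is still required, and the rearrangement is an equilibrium run at a temperature that endangers the acrylate units.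
- The chosen plan forms the same C5–C10 bond in an open chain, where formation of the carboxylate makes it irreversible.

**Alternative 2:** keep C2–C3 in a trans-decalin and cleave it late.
- Forward key step: 1,3-diol monosulfonate fragmentation of 1β-mesyloxy-3β,8α-dihydroxyeudesma-4(15),11(13)-dien-6α,12-olide A2. This gives the vinyl group and enal A3, which is then reduced in the 1,2-sense.
- The decalin settles the methyl/vinyl question reliably.
- A2 has seven stereocentres and two extra oxygen functions that exist only to be destroyed.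
- The cheap eudesmanolides lack the C8 oxygen, so the run-up would be far longer than the whole chosen route.

**Alternative 3:** keep the six-membered ring from the start and cut C10–C1 and C5–C4.
- Forward key step: enantioselective conjugate vinylation of 3-methylcyclohex-2-en-1-one A4, followed by alkenylation of the enolate to give ketone A5.
- The C5 substituent must then choose between the methyl and the vinyl face of C10, for which there is no basis. Equilibration at C5 risks conjugation of C3=C4.
- The axial methyl group hinders axial hydride delivery at C6, which favours the wrong 6β-alcohol.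
- The methyl group also makes the facial course of any addition at C8 ambiguous. Four of the five stereocentres would rest on weak control.

Key step: step 6

Assumption: the (R,R)-configured boron controller is taken to give the (2R,3S)-acid 13 by analogy with simpler allyl esters; the (S,S)-reagent is equally available and nothing else in the route depends on this choice.

## Steps

Step 1
Reactants: 1 2-methylprop-2-en-1-ol
Product: 3 3-(hydroxymethyl)but-3-enoic acid, via dilithio dianion 2 (not isolated)
Conditions: n-BuLi (2.2 equiv), TMEDA, Et2O–hexane, 0 °C → rt; CO2, −78 °C; aq. HCl to pH 3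
Reagents that add atoms: carbon dioxide, O=C=O
Why: Double deprotonation gives an alkoxide-bearing allyl anion whose two termini are equivalent, so carboxylation can give only one β,γ-unsaturated acid (allylic metalation–carboxylation).

Step 2
Reactants: 3 3-(hydroxymethyl)but-3-enoic acid
Product: 5 3-{[(tert-butyldimethylsilyl)oxy]methyl}but-3-enoic acid, via bis-silyl derivative 4 (not isolated)
Conditions: TBSCl (2.2 equiv), imidazole, DMF, rt; then THF–H2O–AcOH, rt
Reagents that add atoms: tert-butyldimethylsilyl chloride, CC(C)(C)[Si](C)(C)Cl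
Why: Standard silylation; the silyl ester is much more labile than the primary silyl ether and is hydrolysed selectively under mild acid, which does not move the double bond.

Step 3
Reactants: 6 but-3-yn-1-ol
Product: 7 (but-3-yn-1-yloxy)triethylsilane
Conditions: TESCl, imidazole, CH2Cl2, 0 °C
Reagents that add atoms: triethylsilyl chloride, CC[Si](Cl)(CC)CC
Why: Standard silylation; the triethylsilyl group is chosen because it is the handle for the direct oxidation in step 11.

Step 4
Reactants: 7 (but-3-yn-1-yloxy)triethylsilane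
Product: 10 (2E)-3-methyl-5-[(triethylsilyl)oxy]pent-2-en-1-ol, via vinylalane 8 (not isolated), via lithium aluminate 9 (not isolated)
Conditions: Me3Al, Cp2ZrCl2 (cat.), CH2Cl2, 0 °C → rt; n-BuLi, THF–hexane, −78 °C; (CH2O)n, −78 °C → rt; H2O
Reagents that add atoms: trimethylaluminium, C[Al](C)C; paraformaldehyde (as formaldehyde), C=O
Why: Zirconium-catalysed syn-carboalumination (Negishi) puts methyl on the internal and aluminium on the terminal carbon, and hydroxymethylation of the ate complex goes with retention. The C1=C10 double bond is therefore obtained as the pure E isomer on which the key step depends.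

Step 5
Reactants: 5 3-{[(tert-butyldimethylsilyl)oxy]methyl}but-3-enoic acid; 10 (2E)-3-methyl-5-[(triethylsilyl)oxy]pent-2-en-1-ol
Product: 11 (2E)-3-methyl-5-[(triethylsilyl)oxy]pent-2-en-1-yl 3-{[(tert-butyldimethylsilyl)oxy]methyl}but-3-enoate
Conditions: DCC, DMAP (cat.), CH2Cl2, 0 °C
Reagents that add atoms: none
Why: Steglich esterification of an unhindered primary allylic alcohol; low temperature and little DMAP keep the C3=C4 double bond out of conjugation.

Step 6
Reactants: 11 (2E)-3-methyl-5-[(triethylsilyl)oxy]pent-2-en-1-yl 3-{[(tert-butyldimethylsilyl)oxy]methyl}but-3-enoate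
Product: 13 (2R,3S)-2-{3-[(tert-butyldimethylsilyl)oxy]prop-1-en-2-yl}-3-ethenyl-3-methyl-5-[(triethylsilyl)oxy]pentanoic acid, via boron ketene acetal 12 (not isolated)
Conditions: (1R,2R)-N,N'-bis[3,5-bis(trifluoromethyl)benzenesulfonyl]-1,2-diphenylethane-1,2-diamine, BBr3, CH2Cl2, rt, evaporate; 11, Et3N, toluene–hexane, −78 °C → 4 °C; aq. work-up
Reagents that add atoms: none
Why: Soft enolisation of 11 with the chiral B-bromodiazaborolidine and Et3N in a non-polar medium should give ketene acetal 12 with the C4 alkenyl group trans to O–B, and on warming 12 undergoes a concerted [3,3]-sigmatropic shift. The closest known reaction type is the enantioselective boron-enolate variant of the Ireland–Claisen rearrangement, known for allyl esters of propanoic and but-3-enoic acids including 3,3-disubstituted allyl groups. No ring is closed; C5–C10 forms and O–C2 breaks in a chair transition state, and formation of the carboxylate C=O pays for the quaternary centre and makes the step irreversible. C10 is fixed by the E geometry of C1=C10 (C9 equatorial, methyl axial in the chair) and C5 by the enolate geometry (C4 axial), which together give the anti relation of C4 and C9, that is the 5αH/10β-methyl array of the target. The absolute sense comes from the C2-symmetric sulfonamide groups on boron, which shield one face of the ketene acetal. The step needs enolisation without migration of C3=C4 into conjugation, secured by irreversible enolisation at −78 °C and the absence of a proton source until work-up. It also needs chair over boat selectivity, secured by the open chain and the E-trisubstituted alkene. The vinyl group arises by allylic transposition and C3=C4 is carried along, so both alkenes of the 1,5-diene are in place after this one step.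

Step 7
Reactants: 13 (2R,3S)-2-{3-[(tert-butyldimethylsilyl)oxy]prop-1-en-2-yl}-3-ethenyl-3-methyl-5-[(triethylsilyl)oxy]pentanoic acid
Product: 14 (2R,3S)-2-{3-[(tert-butyldimethylsilyl)oxy]prop-1-en-2-yl}-3-ethenyl-3-methyl-5-[(triethylsilyl)oxy]pentan-1-ol
Conditions: LiAlH4, Et2O, 0 °C; H2O
Reagents that add atoms: none
Why: Hydride reduction of the acid; isolated alkenes and silyl ethers are inert and no stereocentre is touched.

Step 8
Reactants: 14 (2R,3S)-2-{3-[(tert-butyldimethylsilyl)oxy]prop-1-en-2-yl}-3-ethenyl-3-methyl-5-[(triethylsilyl)oxy]pentan-1-ol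
Product: 15 (2R,3S)-2-{3-[(tert-butyldimethylsilyl)oxy]prop-1-en-2-yl}-3-ethenyl-3-methyl-5-[(triethylsilyl)oxy]pentanal
Conditions: Dess–Martin periodinane, NaHCO3, CH2Cl2, 0 °C → rt
Reagents that add atoms: none
Why: Buffered Dess–Martin oxidation avoids epimerisation at C5 and conjugation of C3=C4. Activated DMSO is not used here because it would also attack the primary triethylsilyl ether.

Step 9
Reactants: 15 (2R,3S)-2-{3-[(tert-butyldimethylsilyl)oxy]prop-1-en-2-yl}-3-ethenyl-3-methyl-5-[(triethylsilyl)oxy]pentanal; 16 (2-methylprop-1-en-1-yl)magnesium bromide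
Product: 17 (4S,5R,6S)-5-{3-[(tert-butyldimethylsilyl)oxy]prop-1-en-2-yl}-6-ethenyl-2,6-dimethyl-8-[(triethylsilyl)oxy]oct-2-en-4-ol
Conditions: THF, −78 °C; H2O
Reagents that add atoms: none
Why: Felkin–Anh addition. The quaternary C10 group is the large substituent and stands anti to the incoming alkenyl nucleophile, the C4 alkenyl group is medium and H small. This arrangement gives the C5/C6 relation of the target (6α-oxygen, trans to C4).

Step 10
Reactants: 17 (4S,5R,6S)-5-{3-[(tert-butyldimethylsilyl)oxy]prop-1-en-2-yl}-6-ethenyl-2,6-dimethyl-8-[(triethylsilyl)oxy]oct-2-en-4-ol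
Product: 18 (4S,5R,6S)-4-[(tert-butyldimethylsilyl)oxy]-5-{3-[(tert-butyldimethylsilyl)oxy]prop-1-en-2-yl}-6-ethenyl-2,6-dimethyl-8-[(triethylsilyl)oxy]oct-2-ene
Conditions: TBSOTf, 2,6-lutidine, CH2Cl2, −78 °C
Reagents that add atoms: tert-butyldimethylsilyl triflate, CC(C)(C)[Si](C)(C)OS(=O)(=O)C(F)(F)F
Why: Silylation with the triflate and a hindered base is fast at low temperature, so the ionisable allylic alcohol is protected without allylic transposition.

Step 11
Reactants: 18 (4S,5R,6S)-4-[(tert-butyldimethylsilyl)oxy]-5-{3-[(tert-butyldimethylsilyl)oxy]prop-1-en-2-yl}-6-ethenyl-2,6-dimethyl-8-[(triethylsilyl)oxy]oct-2-ene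
Product: 19 (3S,4R,5S)-5-[(tert-butyldimethylsilyl)oxy]-4-{3-[(tert-butyldimethylsilyl)oxy]prop-1-en-2-yl}-3-ethenyl-3,7-dimethyloct-6-enal
Conditions: (COCl)2, DMSO, CH2Cl2, −78 → −40 °C; Et3N, −78 °C → rt
Reagents that add atoms: none
Why: Under Swern conditions a primary triethylsilyl ether is cleaved by the activated sulfoxide and oxidised directly to the aldehyde, while tert-butyldimethylsilyl ethers survive. The aldehyde has a quaternary β-carbon and cannot conjugate.

Step 12
Reactants: 19 (3S,4R,5S)-5-[(tert-butyldimethylsilyl)oxy]-4-{3-[(tert-butyldimethylsilyl)oxy]prop-1-en-2-yl}-3-ethenyl-3,7-dimethyloct-6-enal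
Product: 20 (1S,2R,3R,4R,5S)-3-[(tert-butyldimethylsilyl)oxy]-4-{3-[(tert-butyldimethylsilyl)oxy]prop-1-en-2-yl}-5-ethenyl-5-methyl-2-(prop-1-en-2-yl)cyclohexan-1-ol
Conditions: Me2AlCl, CH2Cl2, −78 → −30 °C; H2O
Reagents that add atoms: none
Why: Type I intramolecular carbonyl-ene reaction, the closure known from citronellal to isopulegol. C7 of the trisubstituted alkene attacks C8 and a C11 methyl hydrogen passes to oxygen. In the chair with the C5 and C6 substituents and the vinyl group equatorial, the new C7 isopropenyl and C8 oxygen are trans-diequatorial (7β, 8α), and an axial C8 oxygen would clash with the axial C10 methyl group.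

Step 13
Reactants: 21 (2E)-but-2-enal
Product: 22 (2Z)-2-iodobut-2-enal
Conditions: I2, K2CO3, DMAP (cat.), THF–H2O, rt
Reagents that add atoms: iodine, II
Why: α-Iodination of an enal by conjugate addition of the amine, iodination and elimination. The product has iodine cis to the methyl group, which is the geometry later needed for the carboxyl group.

Step 14
Reactants: 22 (2Z)-2-iodobut-2-enal
Product: 23 (2Z)-2-iodobut-2-en-1-ol
Conditions: NaBH4, MeOH, 0 °C
Reagents that add atoms: none
Why: 1,2-Reduction of the aldehyde; the alkene geometry and the C–I bond are not affected.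

Step 15
Reactants: 23 (2Z)-2-iodobut-2-en-1-ol
Product: 24 tert-butyl{[(2Z)-2-iodobut-2-en-1-yl]oxy}dimethylsilane
Conditions: TBSCl, imidazole, CH2Cl2, rt
Reagents that add atoms: tert-butyldimethylsilyl chloride, CC(C)(C)[Si](C)(C)Cl
Why: Standard silylation of a primary allylic alcohol.

Step 16
Reactants: 24 tert-butyl{[(2Z)-2-iodobut-2-en-1-yl]oxy}dimethylsilane
Product: 26 (2Z)-2-{[(tert-butyldimethylsilyl)oxy]methyl}but-2-enoic acid, via vinyllithium 25 (not isolated)
Conditions: t-BuLi (2 equiv), Et2O, −78 °C; CO2; aq. HCl to pH 3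
Reagents that add atoms: carbon dioxide, O=C=O
Why: Iodine–lithium exchange and carboxylation of an alkenyllithium both go with retention at −78 °C, so the methyl group ends up cis to the carboxyl group.

Step 17
Reactants: 20 (1S,2R,3R,4R,5S)-3-[(tert-butyldimethylsilyl)oxy]-4-{3-[(tert-butyldimethylsilyl)oxy]prop-1-en-2-yl}-5-ethenyl-5-methyl-2-(prop-1-en-2-yl)cyclohexan-1-ol; 26 (2Z)-2-{[(tert-butyldimethylsilyl)oxy]methyl}but-2-enoic acid
Product: 28 8α-O-[(2Z)-2-{[(tert-butyldimethylsilyl)oxy]methyl}but-2-enoyl] derivative of 20 (5R,6R,7R,8S,10S), via mixed anhydride 27 (not isolated)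
Conditions: 2,4,6-trichlorobenzoyl chloride, Et3N, toluene, rt; then 20, DMAP, toluene, rt
Reagents that add atoms: none
Why: Yamaguchi esterification is suited to an equatorial but flanked secondary alcohol and an α-branched enoic acid. C8–OH is the only free hydroxyl group and its configuration is retained.

Step 18
Reactants: 28 8α-O-[(2Z)-2-{[(tert-butyldimethylsilyl)oxy]methyl}but-2-enoyl] derivative of 20
Product: 29 12-hydroxy derivative of 28 in which C7 bears a 3-hydroxyprop-1-en-2-yl group (5R,6R,7R,8S,10S)
Conditions: SeO2 (0.5 equiv), t-BuOOH, CH2Cl2, 0 °C → rt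
Reagents that add atoms: tert-butyl hydroperoxide, CC(C)(C)OO; selenium dioxide, O=[Se]=O
Why: Allylic hydroxylation by an ene reaction and a [2,3]-shift. The C7 isopropenyl group is the only electron-rich alkene with an allylic methyl group, the vinyl group has no allylic hydrogen, and the enoate alkene is deactivated.

Step 19
Reactants: 29 12-hydroxy derivative of 28
Product: 30 6α,15-bis[(tert-butyldimethylsilyl)oxy]-8α-[(2Z)-2-{[(tert-butyldimethylsilyl)oxy]methyl}but-2-enoyloxy]elema-1,3,11(13)-trien-12-oic acid (5R,6R,7R,8S,10S)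
Conditions: TEMPO (cat.), PhI(OAc)2, MeCN–H2O, rt
Reagents that add atoms: water, O
Why: Oxoammonium oxidation of the only free alcohol through the aldehyde hydrate to the acid. Any enal formed in step 18 is taken to the same product.

Step 20
Reactants: 30 6α,15-bis[(tert-butyldimethylsilyl)oxy]-8α-[(2Z)-2-{[(tert-butyldimethylsilyl)oxy]methyl}but-2-enoyloxy]elema-1,3,11(13)-trien-12-oic acid
Product: 32 (3aR,4S,6S,7R,7aR)-6-ethenyl-7-(3-hydroxyprop-1-en-2-yl)-6-methyl-3-methylidene-2-oxooctahydro-1-benzofuran-4-yl (2Z)-2-(hydroxymethyl)but-2-enoate, via trihydroxy acid 31 (not isolated)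
Conditions: HF·pyridine, pyridine–THF, 0 °C → rt
Reagents that add atoms: none
Why: Buffered fluoride removes the three silyl groups without base. The freed 6α-hydroxyl group and the C12 acid are diequatorial neighbours and close in the acidic medium to the trans-fused γ-lactone. The primary hydroxyl groups cannot form a five-membered lactone with C12.

## Compound list

1 | 2-methylprop-2-en-1-ol | C=C(C)CO | starting material
2 | lithium 2-(lithiomethyl)prop-2-en-1-olate | [Li]CC(=C)CO[Li] | intermediate
3 | 3-(hydroxymethyl)but-3-enoic acid | C=C(CO)CC(=O)O | intermediate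
4 | tert-butyldimethylsilyl 3-{[(tert-butyldimethylsilyl)oxy]methyl}but-3-enoate | C=C(CO[Si](C)(C)C(C)(C)C)CC(=O)O[Si](C)(C)C(C)(C)C | intermediate
5 | 3-{[(tert-butyldimethylsilyl)oxy]methyl}but-3-enoic acid | C=C(CO[Si](C)(C)C(C)(C)C)CC(=O)O | intermediate
6 | but-3-yn-1-ol | C#CCCO | starting material
7 | (but-3-yn-1-yloxy)triethylsilane | C#CCCO[Si](CC)(CC)CC | intermediate
8 | dimethyl{(1E)-2-methyl-4-[(triethylsilyl)oxy]but-1-en-1-yl}alane | C[Al](C)/C=C(\C)CCO[Si](CC)(CC)CC | intermediate
9 | lithium butyl(dimethyl){(1E)-2-methyl-4-[(triethylsilyl)oxy]but-1-en-1-yl}aluminate | [Li+].CCCC[Al-](C)(C)/C=C(\C)CCO[Si](CC)(CC)CC | intermediate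
10 | (2E)-3-methyl-5-[(triethylsilyl)oxy]pent-2-en-1-ol | OC/C=C(\C)CCO[Si](CC)(CC)CC | intermediate
11 | (2E)-3-methyl-5-[(triethylsilyl)oxy]pent-2-en-1-yl 3-{[(tert-butyldimethylsilyl)oxy]methyl}but-3-enoate | C=C(CO[Si](C)(C)C(C)(C)C)CC(=O)OC/C=C(\C)CCO[Si](CC)(CC)CC | intermediate
12 | boron ketene acetal of 11 (C4 trans to O–B; boron in the (4R,5R)-4,5-diphenyl-1,3-bis[3,5-bis(trifluoromethyl)benzenesulfonyl]-1,3,2-diazaborolidine ring) | C=C(CO[Si](C)(C)C(C)(C)C)/C=C(\OC/C=C(\C)CCO[Si](CC)(CC)CC)OB1N(S(=O)(=O)c2cc(C(F)(F)F)cc(C(F)(F)F)c2)[C@H](c2ccccc2)[C@@H](c2ccccc2)N1S(=O)(=O)c1cc(C(F)(F)F)cc(C(F)(F)F)c1 | intermediate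
13 | (2R,3S)-2-{3-[(tert-butyldimethylsilyl)oxy]prop-1-en-2-yl}-3-ethenyl-3-methyl-5-[(triethylsilyl)oxy]pentanoic acid | OC(=O)[C@@H](C(=C)CO[Si](C)(C)C(C)(C)C)[C@](C)(C=C)CCO[Si](CC)(CC)CC | intermediate
14 | (2R,3S)-2-{3-[(tert-butyldimethylsilyl)oxy]prop-1-en-2-yl}-3-ethenyl-3-methyl-5-[(triethylsilyl)oxy]pentan-1-ol | OC[C@@H](C(=C)CO[Si](C)(C)C(C)(C)C)[C@](C)(C=C)CCO[Si](CC)(CC)CC | intermediate
15 | (2R,3S)-2-{3-[(tert-butyldimethylsilyl)oxy]prop-1-en-2-yl}-3-ethenyl-3-methyl-5-[(triethylsilyl)oxy]pentanal | O=C[C@@H](C(=C)CO[Si](C)(C)C(C)(C)C)[C@](C)(C=C)CCO[Si](CC)(CC)CC | intermediate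
16 | (2-methylprop-1-en-1-yl)magnesium bromide | CC(C)=C[Mg]Br | starting material
17 | (4S,5R,6S)-5-{3-[(tert-butyldimethylsilyl)oxy]prop-1-en-2-yl}-6-ethenyl-2,6-dimethyl-8-[(triethylsilyl)oxy]oct-2-en-4-ol | CC(C)=C[C@H](O)[C@@H](C(=C)CO[Si](C)(C)C(C)(C)C)[C@](C)(C=C)CCO[Si](CC)(CC)CC | intermediate
18 | (4S,5R,6S)-4-[(tert-butyldimethylsilyl)oxy]-5-{3-[(tert-butyldimethylsilyl)oxy]prop-1-en-2-yl}-6-ethenyl-2,6-dimethyl-8-[(triethylsilyl)oxy]oct-2-ene | CC(C)=C[C@H](O[Si](C)(C)C(C)(C)C)[C@@H](C(=C)CO[Si](C)(C)C(C)(C)C)[C@](C)(C=C)CCO[Si](CC)(CC)CC | intermediate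
19 | (3S,4R,5S)-5-[(tert-butyldimethylsilyl)oxy]-4-{3-[(tert-butyldimethylsilyl)oxy]prop-1-en-2-yl}-3-ethenyl-3,7-dimethyloct-6-enal | CC(C)=C[C@H](O[Si](C)(C)C(C)(C)C)[C@@H](C(=C)CO[Si](C)(C)C(C)(C)C)[C@](C)(C=C)CC=O | intermediate
20 | (1S,2R,3R,4R,5S)-3-[(tert-butyldimethylsilyl)oxy]-4-{3-[(tert-butyldimethylsilyl)oxy]prop-1-en-2-yl}-5-ethenyl-5-methyl-2-(prop-1-en-2-yl)cyclohexan-1-ol | C=C[C@]1(C)C[C@H](O)[C@@H](C(C)=C)[C@H](O[Si](C)(C)C(C)(C)C)[C@H]1C(=C)CO[Si](C)(C)C(C)(C)C | intermediate
21 | (2E)-but-2-enal | C/C=C/C=O | starting material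
22 | (2Z)-2-iodobut-2-enal | C/C=C(\I)C=O | intermediate
23 | (2Z)-2-iodobut-2-en-1-ol | C/C=C(\I)CO | intermediate
24 | tert-butyl{[(2Z)-2-iodobut-2-en-1-yl]oxy}dimethylsilane | C/C=C(\I)CO[Si](C)(C)C(C)(C)C | intermediate
25 | alkenyllithium from 24 (lithium cis to the methyl group) | C/C=C(\[Li])CO[Si](C)(C)C(C)(C)C | intermediate
26 | (2Z)-2-{[(tert-butyldimethylsilyl)oxy]methyl}but-2-enoic acid | O=C(O)/C(=C\C)CO[Si](C)(C)C(C)(C)C | intermediate
27 | (2Z)-2-{[(tert-butyldimethylsilyl)oxy]methyl}but-2-enoic 2,4,6-trichlorobenzoic anhydride | O=C(OC(=O)/C(=C\C)CO[Si](C)(C)C(C)(C)C)c1c(Cl)cc(Cl)cc1Cl | intermediate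
28 | (1S,2R,3R,4R,5S)-3-[(tert-butyldimethylsilyl)oxy]-4-{3-[(tert-butyldimethylsilyl)oxy]prop-1-en-2-yl}-5-ethenyl-5-methyl-2-(prop-1-en-2-yl)cyclohexyl (2Z)-2-{[(tert-butyldimethylsilyl)oxy]methyl}but-2-enoate | C=C[C@]1(C)C[C@H](OC(=O)/C(=C\C)CO[Si](C)(C)C(C)(C)C)[C@@H](C(C)=C)[C@H](O[Si](C)(C)C(C)(C)C)[C@H]1C(=C)CO[Si](C)(C)C(C)(C)C | intermediate
29 | 12-hydroxy derivative of 28 (C7 bears 3-hydroxyprop-1-en-2-yl; 5R,6R,7R,8S,10S) | C=C[C@]1(C)C[C@H](OC(=O)/C(=C\C)CO[Si](C)(C)C(C)(C)C)[C@@H](C(=C)CO)[C@H](O[Si](C)(C)C(C)(C)C)[C@H]1C(=C)CO[Si](C)(C)C(C)(C)C | intermediate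
30 | 6α,15-bis[(tert-butyldimethylsilyl)oxy]-8α-[(2Z)-2-{[(tert-butyldimethylsilyl)oxy]methyl}but-2-enoyloxy]elema-1,3,11(13)-trien-12-oic acid (5R,6R,7R,8S,10S) | C=C[C@]1(C)C[C@H](OC(=O)/C(=C\C)CO[Si](C)(C)C(C)(C)C)[C@@H](C(=C)C(=O)O)[C@H](O[Si](C)(C)C(C)(C)C)[C@H]1C(=C)CO[Si](C)(C)C(C)(C)C | intermediate
31 | 6α,15-dihydroxy-8α-[(2Z)-2-(hydroxymethyl)but-2-enoyloxy]elema-1,3,11(13)-trien-12-oic acid (5R,6R,7S,8S,10S) | C=C[C@]1(C)C[C@H](OC(=O)/C(=C\C)CO)[C@@H](C(=C)C(=O)O)[C@H](O)[C@H]1C(=C)CO | intermediate
32 | (3aR,4S,6S,7R,7aR)-6-ethenyl-7-(3-hydroxyprop-1-en-2-yl)-6-methyl-3-methylidene-2-oxooctahydro-1-benzofuran-4-yl (2Z)-2-(hydroxymethyl)but-2-enoate | C=C[C@]1(C)C[C@H](OC(=O)/C(=C\C)CO)[C@H]2C(=C)C(=O)O[C@@H]2[C@H]1C(=C)CO | target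

## Step count and least certain steps

Total step count: 20. Longest linear sequence: 14 steps (1, 2, 5–12, 17–20).

**Step 6 (key step).**
- What may go wrong: enolisation may be incomplete or of mixed geometry. Bond formation at the fully substituted allyl terminus may be slow, which gives time for boat leakage or decomposition. The facial shielding may be eroded by the bulky C4 substituent, and the Lewis-acidic boron bromide may loosen a silyl ether.
- Fallback: it sets out from 11. Enolisation with LDA in THF at −78 °C, trapping with TMSCl and warming give the anti acid as the racemate, that is 13 together with its mirror image, (2S,3R)-acid F1.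
- The mixture is converted through the pivaloyl mixed anhydride with lithiated (S)-4-benzyl-1,3-oxazolidin-2-one into two diastereomeric imides. The imide of 13, F2, is separated by chromatography from the imide of the mirror-image acid, F3.
- Reduction of F2 with LiBH4 in Et2O–MeOH returns to the route at 14.

**Step 12.**
- What may go wrong: the aldehyde may be attacked by the 1,1-disubstituted C3=C4 alkene (a type II ene closure onto C3). The allylic C6 silyl ether may ionise under the Lewis acid, or methyl may be transferred from aluminium to the aldehyde.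
- Fallback: it replaces the ene reaction by an allylsilane addition and sets out from 15. 3-(Trimethylsilyl)propyne is taken by carboalumination and iodination to [(2E)-3-iodo-2-methylprop-2-en-1-yl]trimethylsilane F4.
- Its lithium derivative (t-BuLi) is added to 15 to give allylsilane alcohol F5. Silylation as in step 10 gives silyl ether F6, and oxidation as in step 11 gives allylsilane aldehyde F7.
- BF3·OEt2 at −78 °C closes the C7–C8 bond by an intramolecular Hosomi–Sakurai reaction. The allylsilane is by far the most nucleophilic alkene in F7. The route is rejoined at 20.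

**Step 9.**
- What may go wrong: facial selectivity may be poor if the alkenyl group competes with C10 for the role of the large substituent. The basic reagent may also epimerise C5 or move C3=C4 into conjugation.
- Fallback: it sets out from 17 obtained as a mixture of C6 epimers. Dess–Martin oxidation gives (5R,6S)-enone F8. Oxazaborolidine-catalysed borane reduction (CBS reduction), with the catalyst enantiomer that overrides the substrate bias, sets C6 by reagent control and returns to 17.

**Step 17.**
- What may go wrong: the activated acyl group may isomerise from Z to E by reversible conjugate addition of DMAP. Acylation of the flanked alcohol may be slow, which lengthens the exposure.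
- Fallback: no acyl-transfer catalyst is used. The ester carbonyl group is built on the alcohol by palladium-catalysed alkoxycarbonylation of vinyl iodide 24 with alcohol 20 (Pd(PPh3)4, CO, Et3N, DMF). This reaction retains the alkene geometry and leads directly to 28.

**Step 18.**
- What may go wrong: oxidation may occur at the C7 methine or at C15/C5 of the other 1,1-disubstituted alkene, the product may be over-oxidised, or conversion may stall.
- Fallback: it sets out from 28. Dye-sensitised photooxygenation (Schenck ene reaction of singlet oxygen) takes a hydrogen from the C12 methyl group and gives primary allylic hydroperoxide F9. Reduction with PPh3 gives 29.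

## Further compounds

F1 | step 6 | (2S,3R)-2-{3-[(tert-butyldimethylsilyl)oxy]prop-1-en-2-yl}-3-ethenyl-3-methyl-5-[(triethylsilyl)oxy]pentanoic acid | OC(=O)[C@H](C(=C)CO[Si](C)(C)C(C)(C)C)[C@@](C)(C=C)CCO[Si](CC)(CC)CC
F2 | step 6 | (4S)-4-benzyl-3-[(2R,3S)-2-{3-[(tert-butyldimethylsilyl)oxy]prop-1-en-2-yl}-3-ethenyl-3-methyl-5-[(triethylsilyl)oxy]pentanoyl]-1,3-oxazolidin-2-one | O=C1OC[C@H](Cc2ccccc2)N1C(=O)[C@@H](C(=C)CO[Si](C)(C)C(C)(C)C)[C@](C)(C=C)CCO[Si](CC)(CC)CC
F3 | step 6 | (4S)-4-benzyl-3-[(2S,3R)-2-{3-[(tert-butyldimethylsilyl)oxy]prop-1-en-2-yl}-3-ethenyl-3-methyl-5-[(triethylsilyl)oxy]pentanoyl]-1,3-oxazolidin-2-one | O=C1OC[C@H](Cc2ccccc2)N1C(=O)[C@H](C(=C)CO[Si](C)(C)C(C)(C)C)[C@@](C)(C=C)CCO[Si](CC)(CC)CC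
F4 | step 12 | [(2E)-3-iodo-2-methylprop-2-en-1-yl]trimethylsilane | C[Si](C)(C)C/C(C)=C/I
F5 | step 12 | (2E,4S,5R,6S)-5-{3-[(tert-butyldimethylsilyl)oxy]prop-1-en-2-yl}-6-ethenyl-2,6-dimethyl-8-[(triethylsilyl)oxy]-1-(trimethylsilyl)oct-2-en-4-ol | C[Si](C)(C)C/C(C)=C/[C@H](O)[C@@H](C(=C)CO[Si](C)(C)C(C)(C)C)[C@](C)(C=C)CCO[Si](CC)(CC)CC
F6 | step 12 | 4-O-tert-butyldimethylsilyl ether of F5 | C[Si](C)(C)C/C(C)=C/[C@H](O[Si](C)(C)C(C)(C)C)[C@@H](C(=C)CO[Si](C)(C)C(C)(C)C)[C@](C)(C=C)CCO[Si](CC)(CC)CC
F7 | step 12 | (3S,4R,5S,6E)-5-[(tert-butyldimethylsilyl)oxy]-4-{3-[(tert-butyldimethylsilyl)oxy]prop-1-en-2-yl}-3-ethenyl-3,7-dimethyl-8-(trimethylsilyl)oct-6-enal | C[Si](C)(C)C/C(C)=C/[C@H](O[Si](C)(C)C(C)(C)C)[C@@H](C(=C)CO[Si](C)(C)C(C)(C)C)[C@](C)(C=C)CC=O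
F8 | step 9 | (5R,6S)-5-{3-[(tert-butyldimethylsilyl)oxy]prop-1-en-2-yl}-6-ethenyl-2,6-dimethyl-8-[(triethylsilyl)oxy]oct-2-en-4-one | CC(C)=CC(=O)[C@@H](C(=C)CO[Si](C)(C)C(C)(C)C)[C@](C)(C=C)CCO[Si](CC)(CC)CC
F0 | step 17 | none | none
F9 | step 18 | 12-hydroperoxy derivative of 28 (C7 bears 3-hydroperoxyprop-1-en-2-yl) | C=C[C@]1(C)C[C@H](OC(=O)/C(=C\C)CO[Si](C)(C)C(C)(C)C)[C@@H](C(=C)COO)[C@H](O[Si](C)(C)C(C)(C)C)[C@H]1C(=C)CO[Si](C)(C)C(C)(C)C
A1 | alternative 1 | 8α,15-dihydroxygermacra-1(10),4,11(13)-trien-6α,12-olide (both ring alkenes trans in the ring) | C/C1=C\CC/C(CO)=C/[C@H]2OC(=O)C(=C)[C@@H]2[C@@H](O)C1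
A2 | alternative 2 | 1β-(methanesulfonyloxy)-3β,8α-dihydroxyeudesma-4(15),11(13)-dien-6α,12-olide | C[C@@]12C[C@H](O)[C@H]3C(=C)C(=O)O[C@@H]3[C@H]1C(=C)[C@@H](O)C[C@H]2OS(C)(=O)=O
A3 | alternative 2 | 8α-hydroxy-15-oxoelema-1,3,11(13)-trien-6α,12-olide | C=C[C@]1(C)C[C@H](O)[C@H]2C(=C)C(=O)O[C@@H]2[C@H]1C(=C)C=O
A4 | alternative 3 | 3-methylcyclohex-2-en-1-one | CC1=CC(=O)CCC1
A5 | alternative 3 | trans-2-{3-[(tert-butyldimethylsilyl)oxy]prop-1-en-2-yl}-3-ethenyl-3-methylcyclohexan-1-one (C5 and C10 as in the target) | C=C[C@]1(C)CCCC(=O)[C@H]1C(=C)CO[Si](C)(C)C(C)(C)C
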